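The numbers in the tables were generated by integration on assumed constants; the scatter is artificial.

I read each flask at 8.0 d, and in both earlier runs J stands within its scatter from about 3.00 d on, so what matters is where J stalls.

| flask | J | Q | X | remark | time |
|---|---|---|---|---|---|
| Friday's | 0.099 M | 0.040 M | 2.2 mM | run made earlier |  |
| Monday's | 0.099 M | 0.35 M | 2.2 mM | run made earlier |  |
| red | 0.099 M | 0.0500 M | 2.2 mM |  | 8.0 d |
| blue | 0.099 M | 0.150 M | 2.2 mM |  | 8.0 d |
| ochre | 0.099 M | 0.450 M | 2.2 mM |  | 8.0 d |

| run | time / d | D / % | G / % | L / % | J / % |
|---|---|---|---|---|---|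
| Friday's | 1.25 | 0 | 15 | 14 | 72 |
| Friday's | 2.50 | 4 | 7 | 19 | 67 |
| Friday's | 3.00 | 6 | 7 | 20 | 66 |
| Friday's | 5.00 | 7 | 4 | 19 | 65 |
| Friday's | 6.00 | 8 | 4 | 23 | 66 |
| Friday's | 8.00 | 8 | 5 | 22 | 67 |
| Monday's | 1.25 | 7 | 30 | 54 | 8 |
| Monday's | 2.50 | 13 | 17 | 63 | 9 |
| Monday's | 3.00 | 14 | 16 | 66 | 5 |
| Monday's | 5.00 | 19 | 14 | 68 | 4 |
| Monday's | 6.00 | 19 | 13 | 67 | 5 |
| Monday's | 8.00 | 24 | 8 | 60 | 3 |

(readings scatter by 1.5 percentage points)

- the analysis behind the earlier runs scatters by 1.5 percentage points, standard deviation

- which of these there is most of at the end, counted by the J in it, red (J / L / D / G)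
- which of these there is most of at the end, counted by the J in it, blue (J / L / D / G)
- which of these there is most of at the end, counted by the J in it, ochre (J / L / D / G)
- the largest of these amounts at the end, in percent of the J charged, red
- the largest of these amounts at the end, in percent of the J charged, blue
- the largest of these amounts at the end, in percent of the J charged, ochre

Red lies between two plain bounds. If one Q goes with each J, then Q is the limiting reagent in red, charged at 0.0500 M against 0.099 M of J, and J cannot fall below 49.5 %. It should also stay below Friday's 67 %, since red has more Q.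

To tighten this I form a reaction quotient from the last readings: the J turned over the J left, divided by the free Q, which I take as the charge of Q less the J turned. Friday gives 67.2 /M and Monday 127 /M, both readings with their scatter, and these lie 0.276 of a power of ten apart. Their middle in logarithms, 92.5 /M, is the number I carry, the stall quotient.

Solving for the J in red that meets each quotient, Friday's value leaves 59.7 % and Monday's 55.8 %. I commit to 57.6 %, and because that exceeds the 42.4 % turned, J stays ahead of any product in red.

The forecast gives J at 58 % in red, saying “J remains largest at about 58%”, then L at 53 % in blue and L at 63 % in ochre. Its red value, reached by its own count of the J consumed and not by my quotient, falls inside my bracket.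

The flask gives J at 57.3 % in red, inside my bracket, then L at 55.5 % in blue and L at 62.0 % in ochre, each within the forecast's range.

    G + X ⇌ L + X, rate k1*[X]*[G] forward; the back reaction follows from the equilibrium constant (k = 0.288 /M/min)
    X + G → X + D (k = 0.115 /M/min)
    2 X ⇌ Z, settled at all times (K = 662 /M)
    J + Q ⇌ G (K = 12.1 /M, k = 0.0118 /M/min)
    J + Q ⇌ L (K = 58.0 /M, k = 0.00386 /M/min)

Red's own end state, with 16 % of its Q left, gives a quotient of 96.1 /M against the 92.5 /M I carried. The neighbouring flask is ochre with 0.40 M of J, which makes 1.12 equiv of Q to J, the rest held. The carried quotient on those charges leaves 10.5 % of J, and that flask ends with J at 9.98 %.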